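**Retrosynthetic overview**
1. Lappaol A ⇒ desilylation and trans-selective benzylation at lactone C3 with a vanillyl bromide ⇒ a (4R)-4-(arylmethyl)butyrolactone.
2. That lactone ⇒ catalytic enantioselective Baeyer–Villiger ring expansion of a prochiral 3-(arylmethyl)cyclobutanone: the lactone O1–C5 bond forms when one of two enantiotopic CH2 groups migrates to oxygen, driven by release of four-membered-ring strain. Enabling feature: without its C3 benzyl group, lactone C4 is a CH flanked by two ring CH2 groups (C3 and C5), so C2–C3–C4–C5 are the four carbons of a symmetric cyclobutanone, and C5, C4 and the benzylic CH2 are the allyl group of a eugenol-type arene.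
3. Cyclobutanone (a temporary carbocycle) ⇒ dichloroketene [2+2] on the C5 allyl group of the dihydrobenzofuran, then dechlorination.
4. (2S,3R)-Dihydrobenzofuran ⇒ acid-mediated quinone-methide closure (O1–C2) of a 1,2-diarylpropane-1,3-diol ⇒ Evans syn-aldol of an arylacetyl oxazolidinone (from 5-allyl-o-vanillin) with O-silylvanillin; the auxiliary sets C3, the trans closure sets C2.
5. Ring order: dihydrofuran ring of the benzofuran, then the four-membered ketone, then the lactone.

Key step: step 11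

Assumption: aldehydes 1 and 9 are taken as purchasable; otherwise 1 follows from o-vanillin by O-allylation and para-Claisen rearrangement, and 9 from vanillin by silylation.

Abbreviations: TBS = tert-butyldimethylsilyl; TIPS = triisopropylsilyl; Ar* = (2S,3R)-2-[4-(TBS-oxy)-3-methoxyphenyl]-3-[(TBS-oxy)methyl]-7-methoxy-2,3-dihydrobenzofuran-5-yl.

Step 1
Reactants: 1 5-allyl-2-hydroxy-3-methoxybenzaldehyde
Product: 2 5-allyl-3-methoxy-2-(TIPS-oxy)benzaldehyde
Conditions: TIPSOTf, 2,6-lutidine, CH2Cl2, 0 °C → rt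
Reagents that add atoms: triisopropylsilyl trifluoromethanesulfonate, CC(C)[Si](OS(=O)(=O)C(F)(F)F)(C(C)C)C(C)C
Why: O-silylation of the hindered, hydrogen-bonded phenol with the silyl triflate masks it as an acid-stable, fluoride-labile ether that is bulky enough not to lactonise onto the activated acid in step 4.

Step 2
Reactants: 2 5-allyl-3-methoxy-2-(TIPS-oxy)benzaldehyde
Product: 3 [4-allyl-2-methoxy-6-(2-methoxyvinyl)phenoxy]triisopropylsilane (E/Z mixture)
Conditions: Ph3P(CH2OMe)Cl, KN(SiMe3)2, THF, 0 °C → rt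
Reagents that add atoms: (methoxymethyl)triphenylphosphonium chloride, COC[P+](c1ccccc1)(c1ccccc1)c1ccccc1.[Cl-]
Why: Wittig methoxymethylenation adds the one carbon needed for the arylacetic acid, and the E/Z ratio is irrelevant because both enol ethers hydrolyse to the same aldehyde.

Step 3
Reactants: 3 [4-allyl-2-methoxy-6-(2-methoxyvinyl)phenoxy]triisopropylsilane
Product: 5 2-[5-allyl-3-methoxy-2-(TIPS-oxy)phenyl]acetic acid, via arylacetaldehyde 4 (not isolated)
Conditions: 2 M HCl, THF, 45 °C; then NaClO2, NaH2PO4, 2-methyl-2-butene, t-BuOH/H2O, 0 °C → rt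
Reagents that add atoms: water, O; sodium chlorite (NaClO2), [Na+].[O-]Cl=O
Why: Acid hydrolysis of the enol ether gives the sensitive arylacetaldehyde, which is oxidised at once under Pinnick conditions that should spare the allyl group, the aryl silyl ether and the electron-rich ring.

Step 4
Reactants: 5 2-[5-allyl-3-methoxy-2-(TIPS-oxy)phenyl]acetic acid; 6 (S)-4-benzyloxazolidin-2-one
Product: 8 (S)-4-benzyl-3-{2-[5-allyl-3-methoxy-2-(TIPS-oxy)phenyl]acetyl}oxazolidin-2-one, via mixed pivalic anhydride 7 (not isolated)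
Conditions: PivCl, Et3N, THF, −20 °C; then LiCl, 6, −20 °C → rt
Reagents that add atoms: none
Why: N-acylation of the oxazolidinone through the mixed pivalic anhydride (LiCl/Et3N activation, no strong base) should take place at the less hindered carbonyl of the anhydride and attaches the chiral auxiliary.

Step 5
Reactants: 8 (S)-4-benzyl-3-{2-[5-allyl-3-methoxy-2-(TIPS-oxy)phenyl]acetyl}oxazolidin-2-one; 9 4-(TBS-oxy)-3-methoxybenzaldehyde
Product: 12 (4S)-4-benzyl-3-{(2S,3S)-2-[5-allyl-3-methoxy-2-(TIPS-oxy)phenyl]-3-hydroxy-3-[4-(TBS-oxy)-3-methoxyphenyl]propanoyl}oxazolidin-2-one, via boron enolate 10 (not isolated), via boron aldolate 11 (not isolated)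
Conditions: Bu2BOTf, i-Pr2NEt, CH2Cl2, −78 → 0 °C; 9, −78 → 0 °C; then pH 7 buffer, MeOH, 30% H2O2, 0 °C
Reagents that add atoms: none
Why: Evans syn-aldol, in which the Z dibutylboron enolate reacts through a chair (Zimmerman–Traxler) transition state on the face opposite the benzyl group of the (S)-auxiliary and so sets the α-carbon as S (the future benzofuran C3); the carbinol centre is not needed later.

Step 6
Reactants: 12 the syn-aldol adduct
Product: 13 (1S,2R)-2-[5-allyl-3-methoxy-2-(TIPS-oxy)phenyl]-1-[4-(TBS-oxy)-3-methoxyphenyl]propane-1,3-diol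
Conditions: LiBH4, MeOH (1 equiv), THF, 0 °C
Reagents that add atoms: none
Why: Reductive cleavage of the N-acyl oxazolidinone with LiBH4 should give the primary alcohol and return the auxiliary without touching the α-stereocentre, which is no longer enolisable afterwards.

Step 7
Reactants: 13 the bis-silylated 1,3-diol
Product: 15 4-[(2S,3R)-5-allyl-3-(hydroxymethyl)-7-methoxy-2,3-dihydrobenzofuran-2-yl]-2-methoxyphenol, via free bisphenol diol 14 (not isolated)
Conditions: Bu4NF, THF, 0 °C; then TsOH·H2O, THF, rt (dilute)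
Reagents that add atoms: none
Why: Fluoride frees both phenols and acid then ionises the para-hydroxybenzylic alcohol to a quinone methide/benzylic cation that the ortho phenol captures in a 5-exo closure (biomimetic phenylcoumaran formation); the closure is reversible, so C2 should settle trans to the fixed C3 substituent, which gives 2S,3R.

Step 8
Reactants: 15 4-[(2S,3R)-5-allyl-3-(hydroxymethyl)-7-methoxy-2,3-dihydrobenzofuran-2-yl]-2-methoxyphenol
Product: 16 (2S,3R)-5-allyl-2-[4-(TBS-oxy)-3-methoxyphenyl]-3-[(TBS-oxy)methyl]-7-methoxy-2,3-dihydrobenzofuran (Ar*–CH2CH=CH2)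
Conditions: TBSCl, imidazole, DMF, rt
Reagents that add atoms: tert-butyldimethylsilyl chloride, CC(C)(C)[Si](C)(C)Cl
Why: Standard silylation of the phenol and the primary alcohol protects both against the acid chloride, the peracid and the amide base of the following steps.

Step 9
Reactants: 16 Ar*–CH2CH=CH2
Product: 17 2,2-dichloro-3-(Ar*-methyl)cyclobutan-1-one (both configurations at cyclobutane C3)
Conditions: Cl3CCOCl, Zn–Cu couple, POCl3, Et2O, reflux
Reagents that add atoms: trichloroacetyl chloride, ClC(Cl)(Cl)C(Cl)=O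
Why: Thermal [2+2] ketene–alkene cycloaddition, in which dichloroketene made in the flask adds to the terminal alkene with its carbonyl carbon bonding to the terminal CH2 while POCl3 sequesters ZnCl2; the uncontrolled cyclobutane centre becomes non-stereogenic in step 10.

Step 10
Reactants: 17 2,2-dichloro-3-(Ar*-methyl)cyclobutan-1-one
Product: 18 3-(Ar*-methyl)cyclobutan-1-one
Conditions: Zn, NH4Cl, MeOH, rt
Reagents that add atoms: none
Why: Reductive dechlorination of the α,α-dichloroketone by zinc under buffered conditions should leave the silyl ethers intact and gives the locally symmetric ketone with two enantiotopic α-CH2 groups.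

Step 11
Reactants: 18 3-(Ar*-methyl)cyclobutan-1-one
Product: 19 (4R)-4-(Ar*-methyl)dihydrofuran-2(3H)-one
Conditions: Sc(OTf)3 (5 mol %), chiral N,N'-dioxide ligand (6 mol %), m-CPBA (slow addition), EtOAc, −20 °C
Reagents that add atoms: 3-chloroperbenzoic acid (m-CPBA), OOC(=O)c1cccc(Cl)c1
Why: The trivalent scandium complex of a C2-symmetric amino-acid-derived N,N'-dioxide bis(anilide) ligand binds the ketone, m-CPBA adds to the carbonyl to give a Criegee adduct, and one of the two enantiotopic ring CH2 groups shifts from carbon to the peroxide oxygen antiperiplanar to the breaking O–O bond, so that the lactone O1–C5 bond forms with loss of 3-chlorobenzoate; release of the cyclobutanone ring strain should make this migration fast at −20 °C. The closest known reaction type is the catalytic enantioselective Baeyer–Villiger desymmetrisation of prochiral 3-substituted cyclobutanones to 4-substituted butyrolactones. The five-membered lactone closes by ring expansion of the four-membered ketone (1,2-shift of carbon to oxygen with retention at the migrating CH2), not by an end-to-end cyclisation, so no Baldwin constraint applies. The new stereocentre, lactone C4, is the former prochiral cyclobutanone C3, and its R configuration is fixed only by which CH2 the chiral catalyst lets migrate; the ligand antipode is to be assigned beforehand on 3-(3,4-dimethoxybenzyl)cyclobutanone. The step needs enantiotopic-group selectivity (both CH2 groups are primary, so there is no regiochemical issue) and chemoselectivity over the electron-rich arenes and silyl ethers; the first rests on the catalyst because the benzofuran stereocentres lie many bonds away, the second on the much higher reactivity of the strained ketone toward the peracid at low temperature, with slow addition to hold down the uncatalysed pathway.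

Step 12
Reactants: 9 4-(TBS-oxy)-3-methoxybenzaldehyde
Product: 20 [4-(TBS-oxy)-3-methoxyphenyl]methanol
Conditions: NaBH4, MeOH, 0 °C
Reagents that add atoms: none
Why: Borohydride reduction of the aldehyde to the benzylic alcohol, with the aryl silyl ether expected to survive the short reaction at 0 °C.

Step 13
Reactants: 20 [4-(TBS-oxy)-3-methoxyphenyl]methanol
Product: 21 [4-(bromomethyl)-2-methoxyphenoxy](tert-butyl)dimethylsilane
Conditions: CBr4, PPh3, CH2Cl2, 0 °C
Reagents that add atoms: carbon tetrabromide, BrC(Br)(Br)Br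
Why: Appel bromination converts the benzylic alcohol to the bromide under neutral conditions that avoid acid cleavage of the silyl ether.

Step 14
Reactants: 19 (4R)-4-(Ar*-methyl)dihydrofuran-2(3H)-one; 21 [4-(bromomethyl)-2-methoxyphenoxy](tert-butyl)dimethylsilane
Product: 23 (3R,4R)-3-[4-(TBS-oxy)-3-methoxybenzyl]-4-(Ar*-methyl)dihydrofuran-2(3H)-one, via lithium enolate 22 (not isolated)
Conditions: LiN(SiMe3)2, THF, −78 °C; then 21, DMPU, −78 → −40 °C
Reagents that add atoms: none
Why: Alkylation of the lithium enolate of a 4-substituted butyrolactone should occur on the face opposite the C4 substituent, which sets C3 as R and gives the trans-3,4-dibenzyl lactone (the standard enolate alkylation of dibenzylbutyrolactone lignans).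

Step 15
Reactants: 23 (3R,4R)-3-[4-(TBS-oxy)-3-methoxybenzyl]-4-(Ar*-methyl)dihydrofuran-2(3H)-one
Product: 24 Lappaol A
Conditions: Bu4NF, AcOH, THF, 0 °C → rt
Reagents that add atoms: none
Why: Fluoride cleavage of the two aryl and one alkyl silyl ethers, buffered with AcOH so that the lactone and its C3 centre are not exposed to basic phenoxide or fluoride, should release the target.

**Compound list**
1 | 5-allyl-2-hydroxy-3-methoxybenzaldehyde | O=Cc1cc(CC=C)cc(OC)c1O | starting material
2 | 5-allyl-3-methoxy-2-(TIPS-oxy)benzaldehyde | O=Cc1cc(CC=C)cc(OC)c1O[Si](C(C)C)(C(C)C)C(C)C | intermediate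
3 | [4-allyl-2-methoxy-6-(2-methoxyvinyl)phenoxy]triisopropylsilane (E/Z mixture) | COC=Cc1cc(CC=C)cc(OC)c1O[Si](C(C)C)(C(C)C)C(C)C | intermediate
4 | 2-[5-allyl-3-methoxy-2-(TIPS-oxy)phenyl]acetaldehyde | O=CCc1cc(CC=C)cc(OC)c1O[Si](C(C)C)(C(C)C)C(C)C | intermediate (not isolated)
5 | 2-[5-allyl-3-methoxy-2-(TIPS-oxy)phenyl]acetic acid | OC(=O)Cc1cc(CC=C)cc(OC)c1O[Si](C(C)C)(C(C)C)C(C)C | intermediate
6 | (S)-4-benzyloxazolidin-2-one | O=C1N[C@@H](Cc2ccccc2)CO1 | starting material
7 | mixed pivalic anhydride of 5 | CC(C)(C)C(=O)OC(=O)Cc1cc(CC=C)cc(OC)c1O[Si](C(C)C)(C(C)C)C(C)C | intermediate (not isolated)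
8 | (S)-4-benzyl-3-{2-[5-allyl-3-methoxy-2-(TIPS-oxy)phenyl]acetyl}oxazolidin-2-one | O=C(Cc1cc(CC=C)cc(OC)c1O[Si](C(C)C)(C(C)C)C(C)C)N1[C@@H](Cc2ccccc2)COC1=O | intermediate
9 | 4-(TBS-oxy)-3-methoxybenzaldehyde (O-TBS-vanillin) | O=Cc1ccc(O[Si](C)(C)C(C)(C)C)c(OC)c1 | starting material
10 | (Z)-dibutylboron enolate of 8 | CCCCB(CCCC)O/C(N1[C@@H](Cc2ccccc2)COC1=O)=C\c1cc(CC=C)cc(OC)c1O[Si](C(C)C)(C(C)C)C(C)C | intermediate (not isolated)
11 | dibutylboron aldolate of 12 | O=C(N1[C@@H](Cc2ccccc2)COC1=O)[C@@H](c1cc(CC=C)cc(OC)c1O[Si](C(C)C)(C(C)C)C(C)C)[C@H](OB(CCCC)CCCC)c1ccc(O[Si](C)(C)C(C)(C)C)c(OC)c1 | intermediate (not isolated)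
12 | (4S)-4-benzyl-3-{(2S,3S)-2-[5-allyl-3-methoxy-2-(TIPS-oxy)phenyl]-3-hydroxy-3-[4-(TBS-oxy)-3-methoxyphenyl]propanoyl}oxazolidin-2-one | O=C(N1[C@@H](Cc2ccccc2)COC1=O)[C@@H](c1cc(CC=C)cc(OC)c1O[Si](C(C)C)(C(C)C)C(C)C)[C@H](O)c1ccc(O[Si](C)(C)C(C)(C)C)c(OC)c1 | intermediate
13 | (1S,2R)-2-[5-allyl-3-methoxy-2-(TIPS-oxy)phenyl]-1-[4-(TBS-oxy)-3-methoxyphenyl]propane-1,3-diol | OC[C@@H](c1cc(CC=C)cc(OC)c1O[Si](C(C)C)(C(C)C)C(C)C)[C@H](O)c1ccc(O[Si](C)(C)C(C)(C)C)c(OC)c1 | intermediate
14 | (1S,2R)-2-(5-allyl-2-hydroxy-3-methoxyphenyl)-1-(4-hydroxy-3-methoxyphenyl)propane-1,3-diol | OC[C@@H](c1cc(CC=C)cc(OC)c1O)[C@H](O)c1ccc(O)c(OC)c1 | intermediate (not isolated)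
15 | 4-[(2S,3R)-5-allyl-3-(hydroxymethyl)-7-methoxy-2,3-dihydrobenzofuran-2-yl]-2-methoxyphenol | C=CCc1cc(OC)c2c(c1)[C@H](CO)[C@@H](c1ccc(O)c(OC)c1)O2 | intermediate
16 | (2S,3R)-5-allyl-2-[4-(TBS-oxy)-3-methoxyphenyl]-3-[(TBS-oxy)methyl]-7-methoxy-2,3-dihydrobenzofuran | C=CCc1cc(OC)c2c(c1)[C@H](CO[Si](C)(C)C(C)(C)C)[C@@H](c1ccc(O[Si](C)(C)C(C)(C)C)c(OC)c1)O2 | intermediate
17 | 2,2-dichloro-3-(Ar*-methyl)cyclobutan-1-one (both configurations at cyclobutane C3) | O=C1CC(Cc2cc(OC)c3c(c2)[C@H](CO[Si](C)(C)C(C)(C)C)[C@@H](c2ccc(O[Si](C)(C)C(C)(C)C)c(OC)c2)O3)C1(Cl)Cl | intermediate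
18 | 3-(Ar*-methyl)cyclobutan-1-one | O=C1CC(Cc2cc(OC)c3c(c2)[C@H](CO[Si](C)(C)C(C)(C)C)[C@@H](c2ccc(O[Si](C)(C)C(C)(C)C)c(OC)c2)O3)C1 | intermediate
19 | (4R)-4-(Ar*-methyl)dihydrofuran-2(3H)-one | O=C1C[C@@H](Cc2cc(OC)c3c(c2)[C@H](CO[Si](C)(C)C(C)(C)C)[C@@H](c2ccc(O[Si](C)(C)C(C)(C)C)c(OC)c2)O3)CO1 | intermediate
20 | [4-(TBS-oxy)-3-methoxyphenyl]methanol | OCc1ccc(O[Si](C)(C)C(C)(C)C)c(OC)c1 | intermediate
21 | [4-(bromomethyl)-2-methoxyphenoxy](tert-butyl)dimethylsilane | BrCc1ccc(O[Si](C)(C)C(C)(C)C)c(OC)c1 | intermediate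
22 | lithium enolate of 19 | [Li]OC1=C[C@@H](Cc2cc(OC)c3c(c2)[C@H](CO[Si](C)(C)C(C)(C)C)[C@@H](c2ccc(O[Si](C)(C)C(C)(C)C)c(OC)c2)O3)CO1 | intermediate (not isolated)
23 | (3R,4R)-3-[4-(TBS-oxy)-3-methoxybenzyl]-4-(Ar*-methyl)dihydrofuran-2(3H)-one | COc1cc(C[C@H]2C(=O)OC[C@@H]2Cc2cc(OC)c3c(c2)[C@H](CO[Si](C)(C)C(C)(C)C)[C@@H](c2ccc(O[Si](C)(C)C(C)(C)C)c(OC)c2)O3)ccc1O[Si](C)(C)C(C)(C)C | intermediate
24 | Lappaol A, (3R,4R)-3-(4-hydroxy-3-methoxybenzyl)-4-{[(2S,3R)-2-(4-hydroxy-3-methoxyphenyl)-3-(hydroxymethyl)-7-methoxy-2,3-dihydrobenzofuran-5-yl]methyl}dihydrofuran-2(3H)-one | COc1cc(C[C@H]2C(=O)OC[C@@H]2Cc2cc(OC)c3c(c2)[C@H](CO)[C@@H](c2ccc(O)c(OC)c2)O3)ccc1O | target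

**Step count**
Total steps: 15 (13 in the main line, 2 for bromide 21; aldehyde 9 is used twice).
Longest linear sequence: 13 steps (1 → 24 through steps 1–11, 14 and 15).

**Steps most likely to fail, with fallbacks**

Step 11. The catalyst may discriminate poorly between the two enantiotopic CH2 groups because the 3-substituent is a flexible arylmethyl group, and uncatalysed peracid oxidation may compete; either would give a mixture of C4 epimers that differ only at a remote centre and are hard to separate. The fallback sets out from 18 and desymmetrises by deprotonation instead of oxidation. A chiral lithium amide (lithium bis[(S)-1-phenylethyl]amide or its antipode, assigned on the same model ketone) with Me3SiCl in THF at −100 °C should give the silyl enol ether (3R)-3-(Ar*-methyl)-1-(trimethylsilyloxy)cyclobut-1-ene F1. Ozonolysis (O3, CH2Cl2/MeOH, −78 °C) with NaBH4 work-up should give the hydroxy acid (3R)-4-hydroxy-3-(Ar*-methyl)butanoic acid F2, which lactonises on acidification (TsOH, CH2Cl2) and so comes back to the route at 19.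

Step 9. ZnCl2 formed in the flask may ionise the benzylic C2–O bond of the dihydrobenzofuran or strip silyl ethers, and the unactivated alkene may react so slowly that the ketene oligomerises. The fallback sets out from 16 and uses a keteniminium [2+2] cycloaddition that needs no zinc: N,N-dimethylacetamide, Tf2O and 2,4,6-collidine in 1,2-dichloroethane at reflux should give the cyclobutaniminium salt N-[3-(Ar*-methyl)cyclobutylidene]-N-methylmethanaminium triflate F3. Hydrolysis with aqueous NaHCO3 comes back to the route at 18, so 17 is bypassed.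

Step 6. Retro-aldol cleavage of the β-hydroxy imide (both fragments are stabilised by aryl groups) under the basic hydride conditions, or epimerisation of the α-aryl centre, may erode yield and stereochemical purity. The fallback sets out from 12 and masks the carbinol first: Et3SiOTf and 2,6-lutidine in CH2Cl2 at −78 °C should give the triethylsilyl-protected aldol adduct F4, which cannot fragment. LiBH4/MeOH then gives the silyl-protected primary alcohol F5. Bu4NF removes all three silyl groups and comes back to the route at 14, which is cyclised with TsOH to 15 as in step 7.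

**Further compounds**
F1 | step 11 | (3R)-3-(Ar*-methyl)-1-(trimethylsilyloxy)cyclobut-1-ene | C[Si](C)(C)OC1=C[C@H](Cc2cc(OC)c3c(c2)[C@H](CO[Si](C)(C)C(C)(C)C)[C@@H](c2ccc(O[Si](C)(C)C(C)(C)C)c(OC)c2)O3)C1
F2 | step 11 | (3R)-4-hydroxy-3-(Ar*-methyl)butanoic acid | OC(=O)C[C@@H](Cc2cc(OC)c3c(c2)[C@H](CO[Si](C)(C)C(C)(C)C)[C@@H](c2ccc(O[Si](C)(C)C(C)(C)C)c(OC)c2)O3)CO
F3 | step 9 | N-[3-(Ar*-methyl)cyclobutylidene]-N-methylmethanaminium triflate | C[N+](C)=C1CC(Cc2cc(OC)c3c(c2)[C@H](CO[Si](C)(C)C(C)(C)C)[C@@H](c2ccc(O[Si](C)(C)C(C)(C)C)c(OC)c2)O3)C1.[O-]S(=O)(=O)C(F)(F)F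
F4 | step 6 | (4S)-4-benzyl-3-{(2S,3S)-2-[5-allyl-3-methoxy-2-(TIPS-oxy)phenyl]-3-[4-(TBS-oxy)-3-methoxyphenyl]-3-(triethylsilyloxy)propanoyl}oxazolidin-2-one | O=C(N1[C@@H](Cc2ccccc2)COC1=O)[C@@H](c1cc(CC=C)cc(OC)c1O[Si](C(C)C)(C(C)C)C(C)C)[C@H](O[Si](CC)(CC)CC)c1ccc(O[Si](C)(C)C(C)(C)C)c(OC)c1
F5 | step 6 | (2R,3S)-2-[5-allyl-3-methoxy-2-(TIPS-oxy)phenyl]-3-[4-(TBS-oxy)-3-methoxyphenyl]-3-(triethylsilyloxy)propan-1-ol | OC[C@@H](c1cc(CC=C)cc(OC)c1O[Si](C(C)C)(C(C)C)C(C)C)[C@H](O[Si](CC)(CC)CC)c1ccc(O[Si](C)(C)C(C)(C)C)c(OC)c1
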